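## Retrosynthetic overview

1. Both β,γ-unsaturated ketones are unveiled last, by double oxidation of two homoallylic carbinols, followed by desilylation of the phenol.
2. Key disconnection: the CH(OH)–CH2 bond next to the trisubstituted alkene, formed by α-selective, E-retentive carbonyl allylation of a cyclopentylacetaldehyde with the allylbarium of an (E)-aryl-prenyl chloride.
3. The aldehyde half comes from a prenyl δ-lactone, made from a formyl ester (allylation, cross-metathesis) that arises by ozonolysis of an enantioenriched silyl enol ether of meso cis-1,5-dimethylbicyclo[3.3.0]octan-3-one (chiral-base desymmetrisation).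
4. Ring order: both five-membered rings are formed first and together by Weiss–Cook aldol/Michael condensation of biacetyl with dimethyl 3-oxoglutarate (sets the cis vicinal quaternary methyls). One ring is deoxygenated to become the cyclopentane; the other is cleaved to give the two side-chain stubs.
5. The aryl half comes from 4-hydroxy-3-methylbenzaldehyde (bromination, Dakin, silylation, methylation, prenylation, allylic oxidation, chlorination); the arene is bought, not built.

The lithium amide antipode used in step 6 is the one that gives the silyl enol ether enantiomer drawn.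

## Route

Step 1
Reactants: 1 butane-2,3-dione (biacetyl); 2 dimethyl 3-oxopentanedioate (2 equiv)
Product: 3 tetramethyl cis-3,7-dihydroxy-1,5-dimethylbicyclo[3.3.0]octa-2,6-diene-2,4,6,8-tetracarboxylate (bis-enol form)
Conditions: aq. NaHCO3 (pH 8.3), rt, 24 h
Reagents that add atoms: none
Why: Weiss–Cook condensation (two aldol condensations and two Michael additions) builds both five-membered rings at once, and the bicyclo[3.3.0] skeleton allows only the cis fusion, so the two methyl-bearing quaternary carbons are set cis (racemic, no absolute configuration yet).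

Step 2
Reactants: 3 tetraester
Product: 5 cis-1,5-dimethylbicyclo[3.3.0]octane-3,7-dione (meso), via tetracarboxylic acid 4 (not isolated)
Conditions: 1 M HCl/AcOH, reflux
Reagents that add atoms: none
Why: Acid hydrolysis of the four β-keto esters is followed by fourfold decarboxylation of the β-keto acids.

Step 3
Reactants: 5 dione
Product: 6 cis-1,5-dimethylbicyclo[3.3.0]octane-3,7-dione mono(2,2-dimethylpropane-1,3-diyl) ketal (meso)
Conditions: neopentyl glycol (1.0 equiv), p-TsOH (cat.), PhH, reflux, Dean–Stark; dione and bis-ketal recycled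
Reagents that add atoms: 2,2-dimethylpropane-1,3-diol OCC(C)(C)CO
Why: Acid-catalysed ketalisation with one equivalent of diol protects one of the two equivalent ketones (statistical, separable, recyclable).

Step 4
Reactants: 6 monoketal
Product: 8 cis-1,5-dimethylbicyclo[3.3.0]octan-3-one 2,2-dimethylpropane-1,3-diyl ketal (meso), via hydrazone 7 (not isolated)
Conditions: N2H4·H2O, KOH, diethylene glycol, 130 then 200 °C
Reagents that add atoms: none
Why: Wolff–Kishner (Huang-Minlon) reduction removes the free ketone while the base-stable ketal survives.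

Step 5
Reactants: 8 ketal
Product: 9 cis-1,5-dimethylbicyclo[3.3.0]octan-3-one (meso)
Conditions: 2 M HCl, THF, rt
Reagents that add atoms: water O
Why: Acid-catalysed ketal hydrolysis liberates the ketone.

Step 6
Reactants: 9 meso ketone
Product: 11 (1S,5R)-1,5-dimethyl-3-(trimethylsilyloxy)bicyclo[3.3.0]oct-2-ene, via lithium enolate 10 (not isolated)
Conditions: enantiopure bis(1-phenylethyl)amine (the hand that furnishes 11), n-BuLi, LiCl, THF, −78 °C; TMSCl (in situ quench), −100 °C
Reagents that add atoms: chlorotrimethylsilane C[Si](C)(C)Cl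
Why: Enantioselective deprotonation of a meso ketone by a C2-symmetric chiral lithium amide with internal silyl quench distinguishes the enantiotopic α-methylenes, which fixes the absolute configuration of both quaternary centres (never touched again).

Step 7
Reactants: 11 silyl enol ether
Product: 14 2-[(1R,2R)-2-formyl-1,2-dimethylcyclopentyl]acetic acid, via methoxy hydroperoxide 12 (not isolated), via silyl ester 13 (not isolated)
Conditions: O3, CH2Cl2/MeOH, −78 °C; Me2S, −78 °C to rt; H2O work-up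
Reagents that add atoms: ozone [O-][O+]=O
Why: Ozonolysis of the silyl enol ether cleaves the ring into a formyl group on one quaternary carbon and a carboxymethyl group on the other, without affecting the stereocentres.

Step 8
Reactants: 14 aldehyde acid
Product: 15 methyl 2-[(1R,2R)-2-formyl-1,2-dimethylcyclopentyl]acetate
Conditions: MeI, K2CO3, DMF, rt
Reagents that add atoms: iodomethane CI
Why: SN2 O-alkylation of the carboxylate locks the open-chain form; the aldehyde has no α-hydrogen and cannot epimerise or condense.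

Step 9
Reactants: 15 aldehyde ester
Product: 17 (4aR,7aR)-1-allyl-4a,7a-dimethylhexahydrocyclopenta[c]pyran-3(1H)-one (C1 epimers), via hydroxy ester 16 (not isolated)
Conditions: allyl bromide, In, THF/H2O, rt; then p-TsOH (cat.), PhMe, 60 °C
Reagents that add atoms: allyl bromide C=CCBr
Why: Barbier-type indium carbonyl allylation is chemoselective for the aldehyde over the ester, and the cis hydroxyl and ester then lactonise (Thorpe–Ingold assisted); the new carbinol centre is a mixture that is erased in step 24.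

Step 10
Reactants: 17 allyl lactone
Product: 18 (4aR,7aR)-4a,7a-dimethyl-1-(3-methylbut-2-en-1-yl)hexahydrocyclopenta[c]pyran-3(1H)-one (C1 epimers)
Conditions: 2-methyl-2-butene (excess), Grubbs II (3 mol%), CH2Cl2, 40 °C
Reagents that add atoms: 2-methylbut-2-ene CC=C(C)C
Why: Olefin cross-metathesis of a terminal alkene with 2-methyl-2-butene reliably converts allyl into prenyl.

Step 11
Reactants: 18 prenyl lactone
Product: 19 1-[(1R,2R)-2-(2-hydroxyethyl)-1,2-dimethylcyclopentyl]-4-methylpent-3-en-1-ol (carbinol epimers)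
Conditions: LiAlH4, THF, 0 °C to rt
Reagents that add atoms: none
Why: Hydride reduction opens the lactone irreversibly to the 1,5-diol.

Step 12
Reactants: 19 diol
Product: 20 bis(triethylsilyl) ether of 19
Conditions: TESOTf (3 equiv), 2,6-lutidine, CH2Cl2, −78 to 0 °C
Reagents that add atoms: triethylsilyl trifluoromethanesulfonate CC[Si](CC)(CC)OS(=O)(=O)C(F)(F)F
Why: Silylation with the silyl triflate protects both hydroxyls, including the hindered neopentylic secondary one.

Step 13
Reactants: 20 bis-TES ether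
Product: 21 2-[(1R,2R)-1,2-dimethyl-2-(4-methyl-1-triethylsilyloxypent-3-en-1-yl)cyclopentyl]ethanol
Conditions: PPTS (cat.), MeOH/CH2Cl2, 0 °C
Reagents that add atoms: none
Why: Mild acid methanolysis removes only the unhindered primary TES ether, since the secondary one is shielded by the adjacent quaternary carbon.

Step 14
Reactants: 21 primary alcohol
Product: 22 2-[(1R,2R)-1,2-dimethyl-2-(4-methyl-1-triethylsilyloxypent-3-en-1-yl)cyclopentyl]acetaldehyde
Conditions: Dess–Martin periodinane, NaHCO3, CH2Cl2, rt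
Reagents that add atoms: none
Why: Dess–Martin oxidation gives the aldehyde under buffered conditions that leave the silyl ether and alkene intact.

Step 15
Reactants: 23 4-hydroxy-3-methylbenzaldehyde
Product: 24 3-bromo-4-hydroxy-5-methylbenzaldehyde
Conditions: Br2, AcOH, rt
Reagents that add atoms: bromine BrBr
Why: Electrophilic aromatic bromination goes to the only free position ortho to the phenol (para is blocked, the other ortho carries methyl).

Step 16
Reactants: 24 bromo aldehyde
Product: 26 2-bromo-6-methylbenzene-1,4-diol, via aryl formate 25 (not isolated)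
Conditions: 30% H2O2, aq. NaOH, 0 °C to rt, N2; then HCl
Reagents that add atoms: hydrogen peroxide OO
Why: Dakin oxidation of the p-hydroxybenzaldehyde (aryl migration in the peroxide adduct, then formate hydrolysis) places the second oxygen exactly para to the first.

Step 17
Reactants: 26 hydroquinone
Product: 27 2-bromo-6-methyl-4-(triisopropylsilyloxy)phenol
Conditions: TIPSCl (1.05 equiv), imidazole, CH2Cl2, 0 °C
Reagents that add atoms: chlorotriisopropylsilane CC(C)[Si](Cl)(C(C)C)C(C)C
Why: The bulky silyl chloride reacts only at the hydroxyl without ortho substituents; the other is flanked by Br and CH3.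

Step 18
Reactants: 27 mono-silyl ether
Product: 28 (3-bromo-4-methoxy-5-methylphenoxy)triisopropylsilane
Conditions: MeI, K2CO3, acetone, reflux
Reagents that add atoms: iodomethane CI
Why: Williamson methylation of the remaining hindered phenol, with the aryl TIPS ether stable to carbonate in acetone.

Step 19
Reactants: 28 aryl bromide
Product: 30 triisopropyl[4-methoxy-3-methyl-5-(3-methylbut-2-en-1-yl)phenoxy]silane, via aryllithium 29 (not isolated)
Conditions: n-BuLi, THF, −78 °C; CuI (10 mol%), prenyl bromide, −78 to 0 °C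
Reagents that add atoms: 1-bromo-3-methylbut-2-ene CC(C)=CCBr
Why: Bromine–lithium exchange (assisted by the ortho methoxy group) followed by copper-catalysed SN2 allylic substitution gives the prenylarene; lithium sits meta to the silyloxy group, so no retro-Brook shift occurs.

Step 20
Reactants: 30 prenylarene
Product: 31 (E)-4-[2-methoxy-3-methyl-5-(triisopropylsilyloxy)phenyl]-2-methylbut-2-en-1-ol
Conditions: SeO2 (0.5 equiv), t-BuOOH, salicylic acid (cat.), CH2Cl2, 0 °C to rt
Reagents that add atoms: selenium dioxide O=[Se]=O (oxygen carrier); tert-butyl hydroperoxide CC(C)(C)OO (terminal oxidant)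
Why: Riley allylic oxidation (ene reaction then [2,3]-sigmatropic shift) hydroxylates the (E)-methyl of the gem-dimethyl alkene selectively, which sets the E trisubstituted olefin.

Step 21
Reactants: 31 allylic alcohol
Product: 33 (E)-[3-(4-chloro-3-methylbut-2-en-1-yl)-4-methoxy-5-methylphenoxy]triisopropylsilane, via allylic mesylate 32 (not isolated)
Conditions: MsCl, LiCl, 2,4,6-collidine, DMF, 0 °C
Reagents that add atoms: lithium chloride [Li+].[Cl-]
Why: Collington–Meyers chlorination displaces the primary mesylate by chloride in an SN2 reaction, without allylic transposition and with the E geometry kept.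

Step 22
Reactants: 33 allylic chloride (1.5 equiv); 22 aldehyde
Product: 35 (E)-1-[(1R,2R)-1,2-dimethyl-2-(4-methyl-1-triethylsilyloxypent-3-en-1-yl)cyclopentyl]-6-[2-methoxy-3-methyl-5-(triisopropylsilyloxy)phenyl]-4-methylhex-4-en-2-ol (carbinol epimers), via allylbarium chloride 34 (not isolated)
Conditions: Ba* (BaI2 + 2 Li biphenylide), THF, rt; 33, −78 °C, 30 min; then 22, −78 °C
Reagents that add atoms: none
Why: Carbonyl allylation with an allylbarium reagent, which is configurationally stable at −78 °C and attacks through its unsubstituted CH2 (α) terminus, joins the two halves with the E alkene retained; the new carbinol centre is a mixture that is erased in step 24.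

Step 23
Reactants: 35 coupled alcohol
Product: 36 (E)-1-[(1R,2R)-2-(1-hydroxy-4-methylpent-3-en-1-yl)-1,2-dimethylcyclopentyl]-6-[2-methoxy-3-methyl-5-(triisopropylsilyloxy)phenyl]-4-methylhex-4-en-2-ol (carbinol epimers)
Conditions: CSA (cat.), MeOH/CH2Cl2, 0 °C to rt
Reagents that add atoms: none
Why: Acid methanolysis cleaves the alkyl TES ether, while the aryl TIPS ether is stable to acid and stays.

Step 24
Reactants: 36 diol
Product: 37 1-[(1R,2R)-2-{(E)-6-[2-methoxy-3-methyl-5-(triisopropylsilyloxy)phenyl]-4-methyl-2-oxohex-4-en-1-yl}-1,2-dimethylcyclopentyl]-4-methylpent-3-en-1-one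
Conditions: Dess–Martin periodinane (4 equiv), NaHCO3, CH2Cl2, 0 °C to rt
Reagents that add atoms: none
Why: Dess–Martin oxidation under buffered, non-basic conditions converts both homoallylic alcohols into β,γ-unsaturated ketones without conjugation, removes both carbinol stereocentres, and is safe for the arene because the phenol is still silylated.

Step 25
Reactants: 37 diketone silyl ether
Product: 38 1-[(1R,2R)-2-{(E)-6-(5-hydroxy-2-methoxy-3-methylphenyl)-4-methyl-2-oxohex-4-en-1-yl}-1,2-dimethylcyclopentyl]-4-methylpent-3-en-1-one (target)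
Conditions: TBAF/AcOH (1:1), THF, 0 °C
Reagents that add atoms: none
Why: Fluoride cleaves the aryl silyl ether, and the acetic acid buffer prevents enone conjugation and intramolecular aldol of the 1,5-diketone.

## Compound list

1 | butane-2,3-dione | CC(=O)C(C)=O | starting material
2 | dimethyl 3-oxopentanedioate | COC(=O)CC(=O)CC(=O)OC | starting material
3 | tetramethyl cis-3,7-dihydroxy-1,5-dimethylbicyclo[3.3.0]octa-2,6-diene-2,4,6,8-tetracarboxylate | C[C@@]12C(C(=O)OC)=C(O)C(C(=O)OC)[C@]1(C)C(C(=O)OC)=C(O)C2C(=O)OC | intermediate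
4 | cis-1,5-dimethyl-3,7-dioxobicyclo[3.3.0]octane-2,4,6,8-tetracarboxylic acid | C[C@@]12C(C(=O)O)C(=O)C(C(=O)O)[C@]1(C)C(C(=O)O)C(=O)C2C(=O)O | intermediate (not isolated)
5 | cis-1,5-dimethylbicyclo[3.3.0]octane-3,7-dione (meso) | C[C@@]12CC(=O)C[C@]1(C)CC(=O)C2 | intermediate
6 | cis-1,5-dimethylbicyclo[3.3.0]octane-3,7-dione mono(2,2-dimethylpropane-1,3-diyl) ketal | C[C@@]12CC(=O)C[C@]1(C)CC3(OCC(C)(C)CO3)C2 | intermediate
7 | hydrazone of 6 | C[C@@]12CC(=NN)C[C@]1(C)CC3(OCC(C)(C)CO3)C2 | intermediate (not isolated)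
8 | cis-1,5-dimethylbicyclo[3.3.0]octan-3-one 2,2-dimethylpropane-1,3-diyl ketal | C[C@@]12CCC[C@]1(C)CC3(OCC(C)(C)CO3)C2 | intermediate
9 | cis-1,5-dimethylbicyclo[3.3.0]octan-3-one (meso) | C[C@@]12CCC[C@]1(C)CC(=O)C2 | intermediate
10 | lithium (1S,5R)-1,5-dimethylbicyclo[3.3.0]oct-2-en-3-olate | [Li]OC1=C[C@]2(C)CCC[C@]2(C)C1 | intermediate (not isolated)
11 | (1S,5R)-1,5-dimethyl-3-(trimethylsilyloxy)bicyclo[3.3.0]oct-2-ene | C[Si](C)(C)OC1=C[C@]2(C)CCC[C@]2(C)C1 | intermediate
12 | trimethylsilyl 2-[(1R,2R)-2-(hydroperoxy(methoxy)methyl)-1,2-dimethylcyclopentyl]acetate | C[Si](C)(C)OC(=O)C[C@@]1(C)CCC[C@@]1(C)C(OC)OO | intermediate (not isolated)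
13 | trimethylsilyl 2-[(1R,2R)-2-formyl-1,2-dimethylcyclopentyl]acetate | C[Si](C)(C)OC(=O)C[C@@]1(C)CCC[C@@]1(C)C=O | intermediate (not isolated)
14 | 2-[(1R,2R)-2-formyl-1,2-dimethylcyclopentyl]acetic acid | OC(=O)C[C@@]1(C)CCC[C@@]1(C)C=O | intermediate
15 | methyl 2-[(1R,2R)-2-formyl-1,2-dimethylcyclopentyl]acetate | COC(=O)C[C@@]1(C)CCC[C@@]1(C)C=O | intermediate
16 | methyl 2-[(1R,2R)-2-(1-hydroxybut-3-en-1-yl)-1,2-dimethylcyclopentyl]acetate (carbinol epimers) | COC(=O)C[C@@]1(C)CCC[C@@]1(C)C(O)CC=C | intermediate (not isolated)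
17 | (4aR,7aR)-1-allyl-4a,7a-dimethylhexahydrocyclopenta[c]pyran-3(1H)-one (C1 epimers) | O=C1C[C@@]2(C)CCC[C@@]2(C)C(CC=C)O1 | intermediate
18 | (4aR,7aR)-4a,7a-dimethyl-1-(3-methylbut-2-en-1-yl)hexahydrocyclopenta[c]pyran-3(1H)-one (C1 epimers) | O=C1C[C@@]2(C)CCC[C@@]2(C)C(CC=C(C)C)O1 | intermediate
19 | 1-[(1R,2R)-2-(2-hydroxyethyl)-1,2-dimethylcyclopentyl]-4-methylpent-3-en-1-ol (carbinol epimers) | OCC[C@@]1(C)CCC[C@@]1(C)C(O)CC=C(C)C | intermediate
20 | bis(triethylsilyl) ether of 19 | CC[Si](CC)(CC)OCC[C@@]1(C)CCC[C@@]1(C)C(O[Si](CC)(CC)CC)CC=C(C)C | intermediate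
21 | 2-[(1R,2R)-1,2-dimethyl-2-(4-methyl-1-triethylsilyloxypent-3-en-1-yl)cyclopentyl]ethanol | OCC[C@@]1(C)CCC[C@@]1(C)C(O[Si](CC)(CC)CC)CC=C(C)C | intermediate
22 | 2-[(1R,2R)-1,2-dimethyl-2-(4-methyl-1-triethylsilyloxypent-3-en-1-yl)cyclopentyl]acetaldehyde | O=CC[C@@]1(C)CCC[C@@]1(C)C(O[Si](CC)(CC)CC)CC=C(C)C | intermediate
23 | 4-hydroxy-3-methylbenzaldehyde | Cc1cc(C=O)ccc1O | starting material
24 | 3-bromo-4-hydroxy-5-methylbenzaldehyde | Cc1cc(C=O)cc(Br)c1O | intermediate
25 | 3-bromo-4-hydroxy-5-methylphenyl formate | Cc1cc(OC=O)cc(Br)c1O | intermediate (not isolated)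
26 | 2-bromo-6-methylbenzene-1,4-diol | Cc1cc(O)cc(Br)c1O | intermediate
27 | 2-bromo-6-methyl-4-(triisopropylsilyloxy)phenol | Cc1cc(O[Si](C(C)C)(C(C)C)C(C)C)cc(Br)c1O | intermediate
28 | (3-bromo-4-methoxy-5-methylphenoxy)triisopropylsilane | COc1c(C)cc(O[Si](C(C)C)(C(C)C)C(C)C)cc1Br | intermediate
29 | [2-methoxy-3-methyl-5-(triisopropylsilyloxy)phenyl]lithium | COc1c(C)cc(O[Si](C(C)C)(C(C)C)C(C)C)cc1[Li] | intermediate (not isolated)
30 | triisopropyl[4-methoxy-3-methyl-5-(3-methylbut-2-en-1-yl)phenoxy]silane | COc1c(C)cc(O[Si](C(C)C)(C(C)C)C(C)C)cc1CC=C(C)C | intermediate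
31 | (E)-4-[2-methoxy-3-methyl-5-(triisopropylsilyloxy)phenyl]-2-methylbut-2-en-1-ol | COc1c(C)cc(O[Si](C(C)C)(C(C)C)C(C)C)cc1C/C=C(\C)CO | intermediate
32 | methanesulfonate of 31 | COc1c(C)cc(O[Si](C(C)C)(C(C)C)C(C)C)cc1C/C=C(\C)COS(C)(=O)=O | intermediate (not isolated)
33 | (E)-[3-(4-chloro-3-methylbut-2-en-1-yl)-4-methoxy-5-methylphenoxy]triisopropylsilane | COc1c(C)cc(O[Si](C(C)C)(C(C)C)C(C)C)cc1C/C=C(\C)CCl | intermediate
34 | (E)-{4-[2-methoxy-3-methyl-5-(triisopropylsilyloxy)phenyl]-2-methylbut-2-en-1-yl}barium chloride | COc1c(C)cc(O[Si](C(C)C)(C(C)C)C(C)C)cc1C/C=C(\C)C[Ba]Cl | intermediate (not isolated)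
35 | (E)-1-[(1R,2R)-1,2-dimethyl-2-(4-methyl-1-triethylsilyloxypent-3-en-1-yl)cyclopentyl]-6-[2-methoxy-3-methyl-5-(triisopropylsilyloxy)phenyl]-4-methylhex-4-en-2-ol (carbinol epimers) | COc1c(C)cc(O[Si](C(C)C)(C(C)C)C(C)C)cc1C/C=C(\C)CC(O)C[C@@]1(C)CCC[C@@]1(C)C(O[Si](CC)(CC)CC)CC=C(C)C | intermediate
36 | (E)-1-[(1R,2R)-2-(1-hydroxy-4-methylpent-3-en-1-yl)-1,2-dimethylcyclopentyl]-6-[2-methoxy-3-methyl-5-(triisopropylsilyloxy)phenyl]-4-methylhex-4-en-2-ol (carbinol epimers) | COc1c(C)cc(O[Si](C(C)C)(C(C)C)C(C)C)cc1C/C=C(\C)CC(O)C[C@@]1(C)CCC[C@@]1(C)C(O)CC=C(C)C | intermediate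
37 | 1-[(1R,2R)-2-{(E)-6-[2-methoxy-3-methyl-5-(triisopropylsilyloxy)phenyl]-4-methyl-2-oxohex-4-en-1-yl}-1,2-dimethylcyclopentyl]-4-methylpent-3-en-1-one | COc1c(C)cc(O[Si](C(C)C)(C(C)C)C(C)C)cc1C/C=C(\C)CC(=O)C[C@@]1(C)CCC[C@@]1(C)C(=O)CC=C(C)C | intermediate
38 | 1-[(1R,2R)-2-{(E)-6-(5-hydroxy-2-methoxy-3-methylphenyl)-4-methyl-2-oxohex-4-en-1-yl}-1,2-dimethylcyclopentyl]-4-methylpent-3-en-1-one | COc1c(C)cc(O)cc1C/C=C(\C)CC(=O)C[C@@]1(C)CCC[C@@]1(C)C(=O)CC=C(C)C | target

## Step count and risks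

Total steps: 25. Longest linear sequence: 18 (steps 1–14, then 22–25); the aryl branch is steps 15–21.

Three steps most likely to fail:

Step 6 (enantioselectivity of the chiral-base desymmetrisation on a ketone whose α-methylenes are neopentylic). The fallback is a classical resolution that sets out from 9 and returns at 17. Baeyer–Villiger oxidation of 9 (CF3CO3H, Na2HPO4, CH2Cl2) gives the racemic cis-lactone rac-4a,7a-dimethylhexahydrocyclopenta[c]pyran-3(1H)-one F1. Me3Al-mediated aminolysis with (S)-1-phenylethylamine gives two diastereomeric hydroxy amides that are separated by crystallisation or chromatography, the wanted one being 2-[(1R,2R)-2-(hydroxymethyl)-1,2-dimethylcyclopentyl]-N-[(1S)-1-phenylethyl]acetamide F2 (configuration secured by X-ray). Heating with p-TsOH in toluene relactonises it to the enantiopure (4aR,7aR)-4a,7a-dimethylhexahydrocyclopenta[c]pyran-3(1H)-one F3. Opening with MeNHOMe·HCl/Me3Al gives the hydroxy Weinreb amide 2-[(1R,2R)-2-(hydroxymethyl)-1,2-dimethylcyclopentyl]-N-methoxy-N-methylacetamide F4, which is oxidised at once (Dess–Martin) to 2-[(1R,2R)-2-formyl-1,2-dimethylcyclopentyl]-N-methoxy-N-methylacetamide F5. Indium allylation as in step 9 gives 2-[(1R,2R)-2-(1-hydroxybut-3-en-1-yl)-1,2-dimethylcyclopentyl]-N-methoxy-N-methylacetamide F6, which lactonises with p-TsOH in toluene to 17.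

Step 20 (moderate yield, over-oxidation to the enal or incomplete E-selectivity in the SeO2 oxidation). The fallback builds the E alkene by metathesis instead; it sets out from 28 and returns at 31. Bromine–lithium exchange on 28 and copper-catalysed allylation with allyl bromide give [3-allyl-4-methoxy-5-methylphenoxy]triisopropylsilane F7. Cross-metathesis with methacrolein (Grubbs II, benzoquinone additive, CH2Cl2, 40 °C) gives (E)-4-[2-methoxy-3-methyl-5-(triisopropylsilyloxy)phenyl]-2-methylbut-2-enal F8 with the E selectivity typical of trisubstituted enals. Luche reduction (NaBH4, CeCl3, MeOH, 0 °C) gives 31.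

Step 22 (α/γ regioselectivity, Wurtz coupling or incomplete formation of the allylbarium). The fallback reverses the polarity of the aldehyde (Corey–Seebach); it sets out from 22 (with 33) and returns at 35. Propane-1,3-dithiol with MgBr2·OEt2 converts 22 into 2-{[(1R,2R)-1,2-dimethyl-2-(4-methyl-1-triethylsilyloxypent-3-en-1-yl)cyclopentyl]methyl}-1,3-dithiane F9. Lithiation (t-BuLi, THF/HMPA, −78 °C) and SN2 alkylation with 33 give the 2,2-disubstituted dithiane 2-{[(1R,2R)-1,2-dimethyl-2-(4-methyl-1-triethylsilyloxypent-3-en-1-yl)cyclopentyl]methyl}-2-{(E)-4-[2-methoxy-3-methyl-5-(triisopropylsilyloxy)phenyl]-2-methylbut-2-en-1-yl}-1,3-dithiane F10. Hydrolysis (MeI, CaCO3, aq. MeCN) gives (E)-1-[(1R,2R)-1,2-dimethyl-2-(4-methyl-1-triethylsilyloxypent-3-en-1-yl)cyclopentyl]-6-[2-methoxy-3-methyl-5-(triisopropylsilyloxy)phenyl]-4-methylhex-4-en-2-one F11, and NaBH4 reduction (MeOH, 0 °C) gives 35.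

## Further compounds

F1 | step 6 | rac-4a,7a-dimethylhexahydrocyclopenta[c]pyran-3(1H)-one (cis, racemate; one enantiomer drawn) | O=C1C[C@@]2(C)CCC[C@@]2(C)CO1
F2 | step 6 | 2-[(1R,2R)-2-(hydroxymethyl)-1,2-dimethylcyclopentyl]-N-[(1S)-1-phenylethyl]acetamide | C[C@H](NC(=O)C[C@@]1(C)CCC[C@@]1(C)CO)c1ccccc1
F3 | step 6 | (4aR,7aR)-4a,7a-dimethylhexahydrocyclopenta[c]pyran-3(1H)-one | O=C1C[C@@]2(C)CCC[C@@]2(C)CO1
F4 | step 6 | 2-[(1R,2R)-2-(hydroxymethyl)-1,2-dimethylcyclopentyl]-N-methoxy-N-methylacetamide | CON(C)C(=O)C[C@@]1(C)CCC[C@@]1(C)CO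
F5 | step 6 | 2-[(1R,2R)-2-formyl-1,2-dimethylcyclopentyl]-N-methoxy-N-methylacetamide | CON(C)C(=O)C[C@@]1(C)CCC[C@@]1(C)C=O
F6 | step 6 | 2-[(1R,2R)-2-(1-hydroxybut-3-en-1-yl)-1,2-dimethylcyclopentyl]-N-methoxy-N-methylacetamide (carbinol epimers) | CON(C)C(=O)C[C@@]1(C)CCC[C@@]1(C)C(O)CC=C
F7 | step 20 | [3-allyl-4-methoxy-5-methylphenoxy]triisopropylsilane | COc1c(C)cc(O[Si](C(C)C)(C(C)C)C(C)C)cc1CC=C
F8 | step 20 | (E)-4-[2-methoxy-3-methyl-5-(triisopropylsilyloxy)phenyl]-2-methylbut-2-enal | COc1c(C)cc(O[Si](C(C)C)(C(C)C)C(C)C)cc1C/C=C(\C)C=O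
F9 | step 22 | 2-{[(1R,2R)-1,2-dimethyl-2-(4-methyl-1-triethylsilyloxypent-3-en-1-yl)cyclopentyl]methyl}-1,3-dithiane | C1CSC(SC1)C[C@@]1(C)CCC[C@@]1(C)C(O[Si](CC)(CC)CC)CC=C(C)C
F10 | step 22 | 2-{[(1R,2R)-1,2-dimethyl-2-(4-methyl-1-triethylsilyloxypent-3-en-1-yl)cyclopentyl]methyl}-2-{(E)-4-[2-methoxy-3-methyl-5-(triisopropylsilyloxy)phenyl]-2-methylbut-2-en-1-yl}-1,3-dithiane | COc1c(C)cc(O[Si](C(C)C)(C(C)C)C(C)C)cc1C/C=C(\C)CC1(SCCCS1)C[C@@]1(C)CCC[C@@]1(C)C(O[Si](CC)(CC)CC)CC=C(C)C
F11 | step 22 | (E)-1-[(1R,2R)-1,2-dimethyl-2-(4-methyl-1-triethylsilyloxypent-3-en-1-yl)cyclopentyl]-6-[2-methoxy-3-methyl-5-(triisopropylsilyloxy)phenyl]-4-methylhex-4-en-2-one | COc1c(C)cc(O[Si](C(C)C)(C(C)C)C(C)C)cc1C/C=C(\C)CC(=O)C[C@@]1(C)CCC[C@@]1(C)C(O[Si](CC)(CC)CC)CC=C(C)C
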